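**Retrosynthetic overview**
- The route rests on the unit O1–C2(aryl)–C3–C3a with the exocyclic carbon C9 on C3: the dihydrofuran ring plus C9 is a flavanone (2-arylchroman-4-one) whose carbonyl carbon has been pushed out of the ring.
- Late disconnections: the C5 propenal from an aryl bromide (Heck reaction with acrolein diethyl acetal), the C9 isovalerate from a primary alcohol that comes from a methyl ester, and the ring B phenol from its mesylate.
- Key disconnection: the C3–C3a bond, made by oxidative 1,2-shift of ring A in an (R)-flavanone. Flavanone C4 becomes C9, C6 becomes C5 and C8 becomes C7.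
- The flavanone comes from asymmetric rhodium-catalysed 1,4-addition of a mesyloxy-methoxyphenylboronic acid to 6-bromo-8-methoxychromone (this sets C2). The chromone comes from a brominated 2-hydroxyacetophenone and DMF dimethyl acetal.
- Ring order: rings A and B are bought, the pyranone ring is closed in step 2 and contracted to the dihydrofuran ring in step 6.

Key step: step 6

Remark (assumption): both antipodes of the chiral diene ligand of step 5 are available, and the antipode that delivers the aryl group to the face of C2 giving the 2R flavanone is the one used; this assignment would be fixed on a test scale before scale-up.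

**Step 1**
Reactants: 1 1-(2-hydroxy-3-methoxyphenyl)ethanone
Product: 2 1-(5-bromo-2-hydroxy-3-methoxyphenyl)ethanone
Conditions: NBS (1.05 equiv), MeCN, 0 °C → rt
Reagents that add atoms: N-bromosuccinimide, O=C1CCC(=O)N1Br
Why: Electrophilic aromatic bromination in which the phenolic OH, whose two ortho positions are blocked, directs bromine to its para carbon, the carbon that becomes C5 of the target.

**Step 2**
Reactants: 2 1-(5-bromo-2-hydroxy-3-methoxyphenyl)ethanone
Product: 4 6-bromo-8-methoxy-4H-chromen-4-one, via enaminone 3 (not isolated)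
Conditions: Me2NCH(OMe)2, toluene, 100 °C; concentrate; conc. HCl, CH2Cl2, 40 °C
Reagents that add atoms: N,N-dimethylformamide dimethyl acetal, COC(OC)N(C)C
Why: Condensation of the methyl ketone with the amide acetal gives the enaminone, and acid-induced addition of the phenol to its β-carbon with loss of dimethylamine closes the pyranone ring (enaminone route to chromones).

**Step 3**
Reactants: 5 2-methoxy-4-(4,4,5,5-tetramethyl-1,3,2-dioxaborolan-2-yl)phenol
Product: 6 2-methoxy-4-(4,4,5,5-tetramethyl-1,3,2-dioxaborolan-2-yl)phenyl methanesulfonate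
Conditions: MsCl, Et3N, CH2Cl2, 0 °C
Reagents that add atoms: methanesulfonyl chloride, CS(Cl)(=O)=O
Why: O-Sulfonylation of the phenol gives a mesylate that makes ring B electron-poor for steps 5 and 6 and should withstand acid, oxidant and hydride.

**Step 4**
Reactants: 6 2-methoxy-4-(4,4,5,5-tetramethyl-1,3,2-dioxaborolan-2-yl)phenyl methanesulfonate
Product: 7 [3-methoxy-4-(methylsulfonyloxy)phenyl]boronic acid
Conditions: NaIO4, NH4OAc, acetone/H2O (1:1), rt
Reagents that add atoms: water, O
Why: Oxidative deprotection of the pinacol boronate, in which periodate cleaves the pinacol released by hydrolysis to acetone and so drives the equilibrium to the free boronic acid without touching the mesylate.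

**Step 5**
Reactants: 4 6-bromo-8-methoxy-4H-chromen-4-one; 7 [3-methoxy-4-(methylsulfonyloxy)phenyl]boronic acid
Product: 8 (2R)-6-bromo-8-methoxy-2-[3-methoxy-4-(methylsulfonyloxy)phenyl]chroman-4-one
Conditions: [RhCl(C2H4)2]2 (2.5 mol %), chiral 2,5-diphenylbicyclo[2.2.2]octa-2,5-diene (5.5 mol %, antipode as in the remark), KOH (aq, 0.3 equiv), toluene, 30 °C
Reagents that add atoms: none
Why: Hayashi–Miyaura asymmetric 1,4-addition, in which the arylrhodium species formed by transmetalation inserts the chromone C2=C3 bond on the face left open by the chiral diene, setting C2 as R under catalyst control, while the rhodium catalyst should leave the aryl bromide and the mesylate alone.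

**Step 6**
Reactants: 8 (2R)-6-bromo-8-methoxy-2-[3-methoxy-4-(methylsulfonyloxy)phenyl]chroman-4-one
Product: 10 methyl (2R,3R)-5-bromo-7-methoxy-2-[3-methoxy-4-(methylsulfonyloxy)phenyl]-2,3-dihydro-1-benzofuran-3-carboxylate, via methyl enol ether 9 (not isolated)
Conditions: PhI(OAc)2 (1.2 equiv), conc. H2SO4 (0.3 equiv), HC(OMe)3, 0 °C → rt
Reagents that add atoms: trimethyl orthoformate, COC(OC)OC
Why: Acid and the orthoformate turn ketone 8 into methyl enol ether 9, the acid-activated iodane adds to C3 on the face anti to the C2 aryl group and methanol adds at the old carbonyl carbon, giving an α-iodanyl dimethyl ketal whose equatorial C3–I bond lies antiperiplanar to the bond from the ketal carbon to ring A; the ring A carbon then shifts from the ketal carbon to C3 through a phenonium-like bridge while iodobenzene leaves, and the dimethoxycarbenium ion left outside the ring loses a methyl group to give the methyl ester. The closest known reaction type is the oxidative 1,2-aryl migration of aryl ketones, and of flavanones in particular, with trivalent-iodine or trivalent-thallium oxidants in trimethyl orthoformate, which gives methyl trans-2-aryl-2,3-dihydrobenzofuran-3-carboxylates. The dihydrofuran ring O1–C2–C3–C3a–C7a is not closed by cyclisation of a chain but by ring contraction: a 1,2-shift through a three-membered bridged transition structure makes the C3–C3a bond and expels the carbonyl carbon from the six-membered ring. C2 is not touched and keeps the R configuration from step 5, while C3 is set by the substrate: iodane attack anti to the C2 aryl group followed by migration with inversion places the ester trans to the aryl group (2R,3R, the same spatial arrangement as 3S in the target), which is also the more stable epimer. The step needs migration of ring A in preference to migration of ring B, dehydrogenation and simple α-methoxylation: the mesylate makes ring B a poor migrating group and its shift would need a diaxial arrangement, whereas the migrating ring A carbon is ortho to the ring oxygen and is held anti to the leaving group. It also needs enol ether formation to outrun acid-induced opening to the chalcone, which excess orthoformate as water scavenger, low temperature and the electron-poor ring B (a poor support for a benzylic cation at C2) should secure.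

**Step 7**
Reactants: 10 methyl (2R,3R)-5-bromo-7-methoxy-2-[3-methoxy-4-(methylsulfonyloxy)phenyl]-2,3-dihydro-1-benzofuran-3-carboxylate
Product: 11 4-[(2R,3S)-5-bromo-3-(hydroxymethyl)-7-methoxy-2,3-dihydro-1-benzofuran-2-yl]-2-methoxyphenyl methanesulfonate
Conditions: LiBH4 (2 equiv), THF, 0 °C → rt; aq. NH4Cl
Reagents that add atoms: none
Why: Chemoselective borohydride reduction of the ester to the primary alcohol C9–OH, which should leave the aryl bromide and the aryl mesylate untouched and cannot harm C3 because the trans arrangement is the stable one.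

**Step 8**
Reactants: 11 4-[(2R,3S)-5-bromo-3-(hydroxymethyl)-7-methoxy-2,3-dihydro-1-benzofuran-2-yl]-2-methoxyphenyl methanesulfonate
Product: 12 4-[(2R,3S)-5-bromo-3-(hydroxymethyl)-7-methoxy-2,3-dihydro-1-benzofuran-2-yl]-2-methoxyphenol
Conditions: NaOH (2 M aq), MeOH/THF, 60 °C; aq. NH4Cl
Reagents that add atoms: none
Why: Alkaline cleavage of the aryl methanesulfonate (hydroxide attack at sulfur or sulfene elimination) frees the ring B phenol at a stage where no ester or aldehyde is present, and the moderate temperature should keep the phenoxide from opening the dihydrofuran ring.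

**Step 9**
Reactants: 12 4-[(2R,3S)-5-bromo-3-(hydroxymethyl)-7-methoxy-2,3-dihydro-1-benzofuran-2-yl]-2-methoxyphenol
Product: 13 [(2R,3S)-5-bromo-7-methoxy-2-[3-methoxy-4-(3-methylbutanoyloxy)phenyl]-2,3-dihydro-1-benzofuran-3-yl]methyl 3-methylbutanoate
Conditions: iPrCH2COCl (2.5 equiv), Et3N, DMAP (cat.), CH2Cl2, 0 °C → rt
Reagents that add atoms: 3-methylbutanoyl chloride, CC(C)CC(Cl)=O
Why: DMAP-catalysed acylation of both hydroxyl groups with the acid chloride avoids any need to differentiate the phenol from the primary alcohol at this point.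

**Step 10**
Reactants: 13 [(2R,3S)-5-bromo-7-methoxy-2-[3-methoxy-4-(3-methylbutanoyloxy)phenyl]-2,3-dihydro-1-benzofuran-3-yl]methyl 3-methylbutanoate
Product: 14 [(2R,3S)-5-bromo-2-(4-hydroxy-3-methoxyphenyl)-7-methoxy-2,3-dihydro-1-benzofuran-3-yl]methyl 3-methylbutanoate
Conditions: pyrrolidine (2 equiv), CH2Cl2, 0 °C → rt
Reagents that add atoms: none
Why: Chemoselective aminolysis, in which the aryl ester with its phenoxide leaving group reacts with the secondary amine far faster than the alkyl ester, so that only the phenol is released.

**Step 11**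
Reactants: 14 [(2R,3S)-5-bromo-2-(4-hydroxy-3-methoxyphenyl)-7-methoxy-2,3-dihydro-1-benzofuran-3-yl]methyl 3-methylbutanoate
Product: 16 [(2R,3S)-2-(4-hydroxy-3-methoxyphenyl)-7-methoxy-5-[(E)-3-oxoprop-1-enyl]-2,3-dihydro-1-benzofuran-3-yl]methyl 3-methylbutanoate, via diethyl acetal 15 (not isolated)
Conditions: CH2=CHCH(OEt)2 (3 equiv), Pd(OAc)2 (5 mol %), nBu4NOAc, K2CO3, KCl, DMF, 90 °C; then 2 M HCl, THF, rt
Reagents that add atoms: acrolein diethyl acetal, C=CC(OCC)OCC; water, O
Why: Phosphine-free Heck reaction of the aryl bromide with the acrolein acetal, in which syn insertion and syn β-hydride elimination toward the ring give the E-alkene and the acetate and carbonate bases favour the unsaturated acetal, followed by mild acetal hydrolysis that unmasks the enal without cleaving the alkyl ester.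

**Compound list**
1 | 1-(2-hydroxy-3-methoxyphenyl)ethanone | CC(=O)c1cccc(OC)c1O | starting material
2 | 1-(5-bromo-2-hydroxy-3-methoxyphenyl)ethanone | CC(=O)c1cc(Br)cc(OC)c1O | intermediate
3 | (E)-1-(5-bromo-2-hydroxy-3-methoxyphenyl)-3-(dimethylamino)prop-2-en-1-one | CN(C)/C=C/C(=O)c1cc(Br)cc(OC)c1O | intermediate
4 | 6-bromo-8-methoxy-4H-chromen-4-one | COc1cc(Br)cc2c1OC=CC2=O | intermediate
5 | 2-methoxy-4-(4,4,5,5-tetramethyl-1,3,2-dioxaborolan-2-yl)phenol | COc1cc(B2OC(C)(C)C(C)(C)O2)ccc1O | starting material
6 | 2-methoxy-4-(4,4,5,5-tetramethyl-1,3,2-dioxaborolan-2-yl)phenyl methanesulfonate | COc1cc(B2OC(C)(C)C(C)(C)O2)ccc1OS(C)(=O)=O | intermediate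
7 | [3-methoxy-4-(methylsulfonyloxy)phenyl]boronic acid | COc1cc(B(O)O)ccc1OS(C)(=O)=O | intermediate
8 | (2R)-6-bromo-8-methoxy-2-[3-methoxy-4-(methylsulfonyloxy)phenyl]chroman-4-one | COc1cc([C@@H]2Oc3c(OC)cc(Br)cc3C(=O)C2)ccc1OS(C)(=O)=O | intermediate
9 | (2R)-6-bromo-4,8-dimethoxy-2-[3-methoxy-4-(methylsulfonyloxy)phenyl]-2H-chromene | COc1cc([C@@H]2Oc3c(OC)cc(Br)cc3C(OC)=C2)ccc1OS(C)(=O)=O | intermediate
10 | methyl (2R,3R)-5-bromo-7-methoxy-2-[3-methoxy-4-(methylsulfonyloxy)phenyl]-2,3-dihydro-1-benzofuran-3-carboxylate (trans) | COc1cc([C@@H]2Oc3c(OC)cc(Br)cc3[C@H]2C(=O)OC)ccc1OS(C)(=O)=O | intermediate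
11 | 4-[(2R,3S)-5-bromo-3-(hydroxymethyl)-7-methoxy-2,3-dihydro-1-benzofuran-2-yl]-2-methoxyphenyl methanesulfonate | COc1cc([C@@H]2Oc3c(OC)cc(Br)cc3[C@H]2CO)ccc1OS(C)(=O)=O | intermediate
12 | 4-[(2R,3S)-5-bromo-3-(hydroxymethyl)-7-methoxy-2,3-dihydro-1-benzofuran-2-yl]-2-methoxyphenol | COc1cc([C@@H]2Oc3c(OC)cc(Br)cc3[C@H]2CO)ccc1O | intermediate
13 | [(2R,3S)-5-bromo-7-methoxy-2-[3-methoxy-4-(3-methylbutanoyloxy)phenyl]-2,3-dihydro-1-benzofuran-3-yl]methyl 3-methylbutanoate | COc1cc([C@@H]2Oc3c(OC)cc(Br)cc3[C@H]2COC(=O)CC(C)C)ccc1OC(=O)CC(C)C | intermediate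
14 | [(2R,3S)-5-bromo-2-(4-hydroxy-3-methoxyphenyl)-7-methoxy-2,3-dihydro-1-benzofuran-3-yl]methyl 3-methylbutanoate | COc1cc([C@@H]2Oc3c(OC)cc(Br)cc3[C@H]2COC(=O)CC(C)C)ccc1O | intermediate
15 | [(2R,3S)-5-[(E)-3,3-diethoxyprop-1-enyl]-2-(4-hydroxy-3-methoxyphenyl)-7-methoxy-2,3-dihydro-1-benzofuran-3-yl]methyl 3-methylbutanoate | COc1cc([C@@H]2Oc3c(OC)cc(/C=C/C(OCC)OCC)cc3[C@H]2COC(=O)CC(C)C)ccc1O | intermediate
16 | [(2R,3S)-2-(4-hydroxy-3-methoxyphenyl)-7-methoxy-5-[(E)-3-oxoprop-1-enyl]-2,3-dihydro-1-benzofuran-3-yl]methyl 3-methylbutanoate | COc1cc([C@@H]2Oc3c(OC)cc(/C=C/C=O)cc3[C@H]2COC(=O)CC(C)C)ccc1O | target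

**Step count**
Total: 11 steps. Longest linear sequence: 9 steps (steps 1, 2, 5, 6, 7, 8, 9, 10, 11).

**Steps most likely to fail**

1. Step 6 (ring contraction). Possible failures are dehydrogenation of the heterocycle, migration of ring B in place of ring A, α-methoxylation at C3 without any shift, and acid-induced opening and reclosure of the pyranone ring with loss of enantiopurity before the enol ether has formed.

2. Step 5 (asymmetric 1,4-addition). Possible failures are slow aryl transfer to the substituted chromone, protodeboronation of the boronic acid, a second addition to the ketone, and base-induced retro-oxa-Michael opening that erodes the enantiomeric purity. The fallback sets out from 2 and comes back at 8. Vanillin would be mesylated (MsCl, Et3N) to 4-formyl-2-methoxyphenyl methanesulfonate F1. Claisen–Schmidt condensation of 2 with F1 under acid catalysis (HCl generated from SOCl2 in EtOH, which the mesylate tolerates) should give the chalcone F2. Cyclisation with NaOAc in refluxing EtOH should give the racemic flavanone F3. Kinetic resolution of F3 by asymmetric transfer hydrogenation with RhCl(C5Me5)(TsDPEN) (antipode chosen to reduce the 2S enantiomer) and HCO2H/Et3N in EtOAc should convert the unwanted enantiomer into the cis-flavan-4-ol F4, and the unreduced (2R)-flavanone 8 would be separated by chromatography.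

3. Step 11 (Heck reaction). Possible failures are β-hydride elimination toward the acetal carbon (which after hydrolysis leads to the saturated ester), slow oxidative addition into the electron-rich aryl bromide with deposition of palladium black, and phenoxide-induced opening of the dihydrofuran ring at 90 °C. The fallback sets out from 14, passes through 15 and comes back at 16. Suzuki–Miyaura coupling of 14 with commercially available (E)-2-(3,3-diethoxyprop-1-enyl)-4,4,5,5-tetramethyl-1,3,2-dioxaborolane (Pd(dppf)Cl2, K3PO4, dioxane/H2O, 70 °C) should give the same acetal 15, with the alkene geometry fixed in the boronate and no β-hydride elimination involved. Hydrolysis with dilute HCl would then give 16. This fallback makes no compound outside the compound list (F0).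

**Further compounds**
F1 | step 5 | 4-formyl-2-methoxyphenyl methanesulfonate | COc1cc(C=O)ccc1OS(C)(=O)=O
F2 | step 5 | (E)-1-(5-bromo-2-hydroxy-3-methoxyphenyl)-3-[3-methoxy-4-(methylsulfonyloxy)phenyl]prop-2-en-1-one | COc1cc(/C=C/C(=O)c2cc(Br)cc(OC)c2O)ccc1OS(C)(=O)=O
F3 | step 5 | racemic 6-bromo-8-methoxy-2-[3-methoxy-4-(methylsulfonyloxy)phenyl]chroman-4-one | COc1cc(C2Oc3c(OC)cc(Br)cc3C(=O)C2)ccc1OS(C)(=O)=O
F4 | step 5 | 4-[(2S,4S)-6-bromo-4-hydroxy-8-methoxychroman-2-yl]-2-methoxyphenyl methanesulfonate (cis) | COc1cc([C@H]2Oc3c(OC)cc(Br)cc3[C@@H](O)C2)ccc1OS(C)(=O)=O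
F0 | step 11 | none | none
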